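**Retrosynthetic overview**
1. 30 ⇐ 29 by a Schenck ene reaction (C5–OOH, C4=C15). 29 ⇐ enone ester 18 by Luche reduction at C3, conversion of the C7 ester into the acrylate, and angeloylation.
2. 18 ⇐ [4.4.1]propellane ketone 16 by acid cleavage of the temporary C5–C14 bond. C14 stays on C10 as the 10β-methyl and C4=C5 appears.
3. Feature used: the 3β-oxygen on ring A is homoallylic to a C5=C10 ring-fusion double bond and lies on the face of C14. Alcohol 12 can therefore carry CH2 (from 13) to the β face, making C10–C14 and C5–C14 (15).
4. 12 ⇐ Birch reduction of tetralin acid 8, then enzymatic reduction at C3. 8 ⇐ 1 + 2 by Stobbe condensation, asymmetric hydrogenation (C7) and Friedel–Crafts closure.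
5. Ring order: ring A is bought as the arene of 1, ring B is closed in step 3, and the cyclopropane is closed in step 9 and opened in step 11.

Key step: step 9

Numbering: eudesmane numbering is used. Ring A is C1–C5 and C10, ring B is C5–C10, C14 sits on C10, C15 on C4, and C11–C13 on C7. β is the face of C14.
Assumption 1: by analogy with enamide and itaconate hydrogenations, the (R,R) ligand is taken to give the S half-ester 4; if the sense is opposite, the equally available (S,S) ligand is used.
Assumption 2: C4 is a transient centre whose faces the Birch protonation should not distinguish, so 9–16 are drawn as 4α-methyl epimers, and the 4β epimers should follow the same steps and merge with them in 18, where C4 is sp2.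

**Step 1**
Reactants: 1 3-methoxy-2-methylbenzaldehyde; 2 dimethyl succinate
Product: 3 (E)-3-(methoxycarbonyl)-4-(3-methoxy-2-methylphenyl)but-3-enoic acid
Conditions: NaOMe, MeOH, reflux; then aq HCl
Reagents that add atoms: none
Why: Stobbe condensation, in which the succinate enolate adds to the aldehyde, the alkoxide lactonises onto the distal ester, and base-induced ring opening gives the E-alkylidene half-ester with its two carboxyl groups already differentiated.

**Step 2**
Reactants: 3
Product: 4 (S)-3-(methoxycarbonyl)-4-(3-methoxy-2-methylphenyl)butanoic acid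
Conditions: [Rh(cod)((R,R)-Et-DuPhos)]BF4 (cat.), NaOMe (cat.), H2 (5 bar), MeOH, rt
Reagents that add atoms: none
Why: Rhodium-catalysed asymmetric hydrogenation of a Stobbe-type itaconate half-ester, in which the carboxylate chelates rhodium as the amide of an enamide does and the C2-symmetric bisphospholane selects the alkene face, setting C7.

**Step 3**
Reactants: 4
Product: 6 methyl (S)-7-methoxy-8-methyl-4-oxo-1,2,3,4-tetrahydronaphthalene-2-carboxylate, via mixed trifluoroacetic anhydride 5 (not isolated)
Conditions: (CF3CO)2O, CF3CO2H, 0 °C → rt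
Reagents that add atoms: trifluoroacetic anhydride, O=C(OC(=O)C(F)(F)F)C(F)(F)F (its acyl group is held only by intermediate 5)
Why: Intramolecular Friedel–Crafts acylation closes ring B (C9–C10) at the only free ortho position, which is also para to the methoxy group, and the acidic medium leaves C7 untouched.

**Step 4**
Reactants: 6
Product: 7 methyl (R)-7-methoxy-8-methyl-1,2,3,4-tetrahydronaphthalene-2-carboxylate
Conditions: Et3SiH, CF3CO2H, rt → 50 °C
Reagents that add atoms: none
Why: Ionic hydrogenation, in which the p-methoxy-stabilised benzylic cation from the protonated aryl ketone takes hydride from the silane twice while the ester is inert (the descriptor changes only through the priority rules).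

**Step 5**
Reactants: 7
Product: 8 (R)-7-methoxy-8-methyl-1,2,3,4-tetrahydronaphthalene-2-carboxylic acid
Conditions: LiOH·H2O, THF–H2O, rt; then aq HCl
Reagents that add atoms: lithium hydroxide, [Li+].[OH-]
Why: Saponification gives the carboxylate, the one carboxyl form that dissolving metal does not reduce, and hydroxide at room temperature should not enolise the α-centre C7.

**Step 6**
Reactants: 8
Product: 10 (2R)-8-methyl-7-oxo-1,2,3,4,5,6,7,8-octahydronaphthalene-2-carboxylic acid (3-oxo-5(10)-ene acid), via dienol ether acid 9 (not isolated)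
Conditions: Li (excess), NH3(l)–THF–t-BuOH, −78 → −33 °C; solid NH4Cl, NH3 evaporated; then (CO2H)2, MeOH–H2O, rt
Reagents that add atoms: water, O
Why: Birch reduction protonates C1 and C4 and keeps the methoxy carbon and both ring-fusion carbons on double bonds, as with 2,3-dialkylanisoles such as 5-methoxytetralin, and oxalic acid then hydrolyses only the enol ether, being too weak to draw C5=C10 into conjugation.

**Step 7**
Reactants: 10
Product: 11 methyl (2R)-8-methyl-7-oxo-1,2,3,4,5,6,7,8-octahydronaphthalene-2-carboxylate (methyl 3-oxo-12,13,14-trinoreudesm-5(10)-en-11-oate)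
Conditions: Me3SiCHN2, toluene–MeOH, 0 °C
Reagents that add atoms: (trimethylsilyl)diazomethane, C[Si](C)(C)C=[N+]=[N-]
Why: Esterification with a diazoalkane is fast and neutral, so neither base nor strong acid reaches the β,γ-unsaturated ketone.

**Step 8**
Reactants: 11
Product: 12 methyl (2R,7S,8S)-7-hydroxy-8-methyl-1,2,3,4,5,6,7,8-octahydronaphthalene-2-carboxylate (methyl 3β-hydroxy-12,13,14-trinoreudesm-5(10)-en-11-oate; 4α-methyl and 7β-ester)
Conditions: ketoreductase (S-selective, from a screening panel), NADP+ (cat.), i-PrOH, K2HPO4/KH2PO4 buffer pH 7, 30 °C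
Reagents that add atoms: none
Why: Enzymatic ketone reduction with cofactor recycling, in which the enzyme pocket fixes the carbonyl face that receives hydride and so sets C3 as S (3β-OH) independently of the remote C7, as hydroxysteroid-dehydrogenase-type enzymes do with 3-oxo-5(10)-ene steroids, while the neutral buffer keeps C5=C10 in place.

**Step 9**
Reactants: 12; 13 diiodomethane
Product: 15 methyl 3β-hydroxy-5β,10β-methano-12,13,14-trinoreudesman-11-oate ([4.4.1]propellane alcohol with C14 bridging C5 and C10 on the β face), via iodomethylzinc alkoxide 14 (not isolated)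
Conditions: Et2Zn, 13, CH2Cl2, −10 °C → rt; aq NH4Cl
Reagents that add atoms: diethylzinc, CC[Zn]CC (zinc is held only by intermediate 14)
Why: Et2Zn turns the 3β-hydroxyl into its zinc alkoxide and exchange with 13 gives the iodomethylzinc alkoxide 14, whose CH2 is passed to C5=C10 in one concerted three-centre step, so that C10–C14 and the temporary C5–C14 bond form together. The reaction type is the hydroxyl-directed Simmons–Smith cyclopropanation (Furukawa variant), known for homoallylic 3-hydroxy-5(10)-enes of the octalin and 19-nor steroid series. The only ring closed is the cyclopropane, by suprafacial [2+1] addition of the tethered carbenoid across the ring-fusion alkene, which makes the [4.4.1]propellane. Both new quaternary centres, C5 and C10, are controlled by C3, because zinc is bound to the β oxygen and can reach only the β face. The step needs facial selectivity on a nearly flat tetrasubstituted alkene: A(1,2) strain against C6H2 should hold the 4α-methyl pseudo-axial, which places the trans 3β-O–Zn bond pseudo-axial above the alkene and lets the methyl group screen the α face. Chemoselectivity is not at stake, since the ester is inert to zinc carbenoids and there is no second alkene.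

**Step 10**
Reactants: 15
Product: 16 methyl 3-oxo-5β,10β-methano-12,13,14-trinoreudesman-11-oate (propellane ketone)
Conditions: Dess–Martin periodinane, CH2Cl2, 0 °C → rt
Reagents that add atoms: none
Why: Dess–Martin oxidation of the secondary alcohol is mild enough to leave the cyclopropane and the ester intact, and it places a carbonyl group two bonds from C5.

**Step 11**
Reactants: 16
Product: 18 methyl 3-oxo-12,13-dinoreudesm-4-en-11-oate (10β-methyl Δ4-3-ketone with 7β-ester), via C3–C4 enol 17 (not isolated)
Conditions: conc. aq HCl, MeOH, reflux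
Reagents that add atoms: none
Why: Acid-catalysed isomerisation of a β-cyclopropyl ketone, known for 5,10-methano-3-keto steroids, in which enol 17 is a vinylcyclopropane whose π system overlaps with the C5–C14 bond standing upright on ring A and not with the in-plane C5–C10 bond, so protonation of the least substituted carbon C14 breaks C5–C14 alone, C10 keeps its configuration, and methanol keeps the methyl ester.

**Step 12**
Reactants: 18
Product: 19 methyl 3β-hydroxy-12,13-dinoreudesm-4-en-11-oate
Conditions: NaBH4, CeCl3·7H2O, MeOH, −20 °C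
Reagents that add atoms: none
Why: Luche reduction, placed here because an enone would not survive the Grignard and amide-base steps that follow, adds hydride 1,2 and axially from the α face, opposite the axial 10β-methyl, which sets C3 again as the pseudo-equatorial 3β-alcohol and spares the ester.

**Step 13**
Reactants: 19
Product: 20 methyl 3β-(tert-butyldimethylsilyloxy)-12,13-dinoreudesm-4-en-11-oate
Conditions: TBSCl, imidazole, DMF, rt
Reagents that add atoms: tert-butyldimethylsilyl chloride, CC(C)(C)[Si](C)(C)Cl
Why: Silylation masks the allylic alcohol with a group that withstands Grignard reagents, amide base and zerovalent palladium and that is no leaving group for the latter.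

**Step 14**
Reactants: 20
Product: 22 3β-(tert-butyldimethylsilyloxy)-13-noreudesm-4-en-11-one (7β-acetyl compound), via Weinreb amide 21 (not isolated)
Conditions: MeNH(OMe)·HCl, i-PrMgCl, THF, −20 → 0 °C; then MeMgBr, 0 °C; aq NH4Cl
Reagents that add atoms: methylmagnesium bromide, C[Mg]Br; N,O-dimethylhydroxylamine hydrochloride, CNOC.Cl (its atoms are held only by intermediate 21)
Why: Weinreb ketone synthesis in one flask, in which the magnesium amide converts the ester into 21 and the chelated adduct of 21 with MeMgBr stops at the ketone stage, the equatorial 7β configuration being also the thermodynamically preferred one.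

**Step 15**
Reactants: 22
Product: 24 3β-(tert-butyldimethylsilyloxy)-13-noreudesma-4,11-dien-11-yl trifluoromethanesulfonate (terminal enol triflate), via potassium enolate 23 (not isolated)
Conditions: KN(SiMe3)2, THF, −78 °C; then PhNTf2, −78 → 0 °C
Reagents that add atoms: N-phenylbis(trifluoromethanesulfonimide), O=S(=O)(N(c1ccccc1)S(=O)(=O)C(F)(F)F)C(F)(F)F; potassium hexamethyldisilazide, C[Si](C)(C)[N-][Si](C)(C)C.[K+] (potassium is held only by intermediate 23)
Why: Kinetic deprotonation of a methyl ketone by a bulky amide at low temperature takes a CH3 proton and not the tertiary C7–H, so C7 is untouched, and O-sulfonylation by the triflimide gives the terminal enol triflate.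

**Step 16**
Reactants: 24
Product: 25 methyl 3β-(tert-butyldimethylsilyloxy)eudesma-4,11(13)-dien-12-oate
Conditions: Pd(PPh3)4 (cat.), CO (1 atm), MeOH, Et3N, DMF, 40 °C
Reagents that add atoms: carbon monoxide, [C-]#[O+]; methanol, CO
Why: Palladium-catalysed methoxycarbonylation of an enol triflate gives the α-substituted acrylate by oxidative addition to zerovalent palladium, CO insertion and methanolysis of the acylpalladium species.

**Step 17**
Reactants: 25
Product: 26 methyl 3β-hydroxyeudesma-4,11(13)-dien-12-oate
Conditions: n-Bu4NF, AcOH, THF, rt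
Reagents that add atoms: none
Why: Fluoride cleavage of the silyl ether, buffered with acetic acid so that no free alkoxide can add to the acrylate.

**Step 18**
Reactants: 26; 27 angelic acid ((Z)-2-methylbut-2-enoic acid)
Product: 29 methyl 3β-angeloyloxyeudesma-4,11(13)-dien-12-oate, via mixed angelic anhydride 28 (not isolated)
Conditions: 27, 2,4,6-trichlorobenzoyl chloride, Et3N, toluene, rt; then 26, 80 °C
Reagents that add atoms: 2,4,6-trichlorobenzoyl chloride, O=C(Cl)c1c(Cl)cc(Cl)cc1Cl (its acyl group is held only by intermediate 28)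
Why: Yamaguchi-type mixed-anhydride esterification without a nucleophilic catalyst is the established way to transfer the angeloyl group without Z to E isomerisation, and since the alcohol attacks the less hindered angeloyl carbonyl and C3–O is not broken, the 3β configuration is kept.

**Step 19**
Reactants: 29
Product: 30 methyl 3β-angeloyloxy-5α-hydroperoxyeudesma-4(15),11(13)-dien-12-oate (target)
Conditions: O2, tetraphenylporphyrin (cat.), visible light, CH2Cl2, −20 °C
Reagents that add atoms: dioxygen, O=O
Why: Schenck ene reaction, in which singlet oxygen attacks only the electron-rich tetrasubstituted C4=C5 bond (acrylate and angelate are electron-poor) from the α face, because the axial 10β-methyl and the 3β-ester close the β face, which sets C5 as 5α-OOH, and it takes hydrogen from the C15 methyl, the group geminal to the bulky, electron-withdrawing C3 carbinyl ester, the 6α-hydrogen being badly aligned, so the double bond moves to C4=C15.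

**Compound list**
1 | 3-methoxy-2-methylbenzaldehyde | COc1cccc(C=O)c1C | starting material
2 | dimethyl succinate | COC(=O)CCC(=O)OC | starting material
3 | (E)-3-(methoxycarbonyl)-4-(3-methoxy-2-methylphenyl)but-3-enoic acid | COC(=O)/C(CC(=O)O)=C/c1cccc(OC)c1C | intermediate
4 | (S)-3-(methoxycarbonyl)-4-(3-methoxy-2-methylphenyl)butanoic acid | COC(=O)[C@@H](Cc1cccc(OC)c1C)CC(=O)O | intermediate
5 | mixed trifluoroacetic anhydride of 4 | COC(=O)[C@@H](Cc1cccc(OC)c1C)CC(=O)OC(=O)C(F)(F)F | intermediate
6 | methyl (S)-7-methoxy-8-methyl-4-oxo-1,2,3,4-tetrahydronaphthalene-2-carboxylate | COC(=O)[C@@H]1CC(=O)c2ccc(OC)c(C)c2C1 | intermediate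
7 | methyl (R)-7-methoxy-8-methyl-1,2,3,4-tetrahydronaphthalene-2-carboxylate | COC(=O)[C@@H]1CCc2ccc(OC)c(C)c2C1 | intermediate
8 | (R)-7-methoxy-8-methyl-1,2,3,4-tetrahydronaphthalene-2-carboxylic acid | OC(=O)[C@@H]1CCc2ccc(OC)c(C)c2C1 | intermediate
9 | (2R)-7-methoxy-8-methyl-1,2,3,4,5,8-hexahydronaphthalene-2-carboxylic acid (3-methoxy-2,5(10)-diene) | OC(=O)[C@@H]1CCC2=C(C1)[C@H](C)C(OC)=CC2 | intermediate
10 | (2R)-8-methyl-7-oxo-1,2,3,4,5,6,7,8-octahydronaphthalene-2-carboxylic acid | OC(=O)[C@@H]1CCC2=C(C1)[C@H](C)C(=O)CC2 | intermediate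
11 | methyl 3-oxo-12,13,14-trinoreudesm-5(10)-en-11-oate | COC(=O)[C@@H]1CCC2=C(C1)[C@H](C)C(=O)CC2 | intermediate
12 | methyl 3β-hydroxy-12,13,14-trinoreudesm-5(10)-en-11-oate (4α-methyl) | COC(=O)[C@@H]1CCC2=C(C1)[C@H](C)[C@@H](O)CC2 | intermediate
13 | diiodomethane | ICI | starting material
14 | iodomethylzinc alkoxide of 12 | COC(=O)[C@@H]1CCC2=C(C1)[C@H](C)[C@@H](O[Zn]CI)CC2 | intermediate
15 | methyl 3β-hydroxy-5β,10β-methano-12,13,14-trinoreudesman-11-oate | COC(=O)[C@@H]1CC[C@]23C[C@@]2(C1)[C@H](C)[C@@H](O)CC3 | intermediate
16 | methyl 3-oxo-5β,10β-methano-12,13,14-trinoreudesman-11-oate | COC(=O)[C@@H]1CC[C@]23C[C@@]2(C1)[C@H](C)C(=O)CC3 | intermediate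
17 | C3–C4 enol of 16 | COC(=O)[C@@H]1CC[C@]23C[C@@]2(C1)C(C)=C(O)CC3 | intermediate
18 | methyl 3-oxo-12,13-dinoreudesm-4-en-11-oate | COC(=O)[C@@H]1CC[C@@]2(C)CCC(=O)C(C)=C2C1 | intermediate
19 | methyl 3β-hydroxy-12,13-dinoreudesm-4-en-11-oate | COC(=O)[C@@H]1CC[C@@]2(C)CC[C@H](O)C(C)=C2C1 | intermediate
20 | methyl 3β-(tert-butyldimethylsilyloxy)-12,13-dinoreudesm-4-en-11-oate | COC(=O)[C@@H]1CC[C@@]2(C)CC[C@H](O[Si](C)(C)C(C)(C)C)C(C)=C2C1 | intermediate
21 | N-methoxy-N-methyl amide of the acid of 20 | CON(C)C(=O)[C@@H]1CC[C@@]2(C)CC[C@H](O[Si](C)(C)C(C)(C)C)C(C)=C2C1 | intermediate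
22 | 3β-(tert-butyldimethylsilyloxy)-13-noreudesm-4-en-11-one | CC(=O)[C@@H]1CC[C@@]2(C)CC[C@H](O[Si](C)(C)C(C)(C)C)C(C)=C2C1 | intermediate
23 | terminal potassium enolate of 22 | C=C([O-])[C@@H]1CC[C@@]2(C)CC[C@H](O[Si](C)(C)C(C)(C)C)C(C)=C2C1.[K+] | intermediate
24 | 3β-(tert-butyldimethylsilyloxy)-13-noreudesma-4,11-dien-11-yl triflate | C=C(OS(=O)(=O)C(F)(F)F)[C@@H]1CC[C@@]2(C)CC[C@H](O[Si](C)(C)C(C)(C)C)C(C)=C2C1 | intermediate
25 | methyl 3β-(tert-butyldimethylsilyloxy)eudesma-4,11(13)-dien-12-oate | C=C(C(=O)OC)[C@@H]1CC[C@@]2(C)CC[C@H](O[Si](C)(C)C(C)(C)C)C(C)=C2C1 | intermediate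
26 | methyl 3β-hydroxyeudesma-4,11(13)-dien-12-oate | C=C(C(=O)OC)[C@@H]1CC[C@@]2(C)CC[C@H](O)C(C)=C2C1 | intermediate
27 | angelic acid | C/C=C(/C)C(=O)O | starting material
28 | angelic 2,4,6-trichlorobenzoic anhydride | C/C=C(/C)C(=O)OC(=O)c1c(Cl)cc(Cl)cc1Cl | intermediate
29 | methyl 3β-angeloyloxyeudesma-4,11(13)-dien-12-oate | C=C(C(=O)OC)[C@@H]1CC[C@@]2(C)CC[C@H](OC(=O)/C(C)=C\C)C(C)=C2C1 | intermediate
30 | methyl 3β-angeloyloxy-5α-hydroperoxyeudesma-4(15),11(13)-dien-12-oate | C=C(C(=O)OC)[C@@H]1CC[C@@]2(C)CC[C@H](OC(=O)/C(C)=C\C)C(=C)[C@]2(OO)C1 | target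

**Total step count:** 19. **Longest linear sequence:** 19 steps (from 1).

**Steps most likely to fail**

**Step 9.** Methylene transfer to the hindered tetrasubstituted alkene may be slower than decay of the carbenoid or O-alkylation of the alkoxide. Carbenoid that is not bound to the alkoxide may also erode the facial selectivity.

The fallback sets out from 12 and comes back at 15. It replaces the tethered zinc carbenoid by a free dihalocarbene, which is much more reactive toward tetrasubstituted alkenes.
- 12 is acetylated (Ac2O, pyridine) to the 3β-acetate F1.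
- Dibromocarbene from PhHgCBr3 (benzene, 80 °C) is added to give the 14,14-dibromopropellane acetate F2.
- Face selection then rests only on the screening of the α face by the pseudo-axial 4α-methyl, so the adducts may have to be separated.
- Both bromines are removed with n-Bu3SnH and AIBN (toluene, reflux) to give the propellane acetate F3.
- K2CO3 in MeOH frees 15.

**Step 19.** Three things may go wrong:
- Uptake of singlet oxygen may be slow, because the allylic ester deactivates the alkene.
- Hydrogen may be taken from C3 or C6 in place of C15.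
- The tertiary allylic hydroperoxide may be lost during long irradiation or on silica.

The fallback sets out from 25 and comes back at 30. It moves the oxygenation ahead of the acylation.
- The more electron-rich silyl ether 25, whose bulky C3 substituent reinforces abstraction from the geminal methyl, is photooxygenated to the 5α-hydroperoxy silyl ether F4.
- The hydroperoxide is masked with 2-methoxypropene and pyridinium tosylate as the 2-methoxyprop-2-yl perketal F5.
- n-Bu4NF gives the perketal alcohol F6.
- Acylation with 28 as in step 18 gives the perketal angelate F7.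
- AcOH–THF–H2O at room temperature releases 30, so the last step becomes a mild hydrolysis.

**Step 8.** No enzyme of the panel may combine full conversion with high face selectivity on both C4 epimers. Long residence in buffer may also let the double bond slip into conjugation.

The fallback sets out from 11 and comes back at 12. It replaces catalyst control by separation and stereoinversion.
- NaBH4 (MeOH, −20 °C) reduces 11 without control at C3.
- 12 is separated from the 3α-alcohol F8.
- F8 is inverted by a Mitsunobu reaction (4-nitrobenzoic acid, PPh3, DIAD, THF) to the 3β-(4-nitrobenzoate) F9.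
- K2CO3 in MeOH converts F9 into 12.

**Further compounds**
F1 | step 9 | methyl 3β-acetoxy-12,13,14-trinoreudesm-5(10)-en-11-oate | COC(=O)[C@@H]1CCC2=C(C1)[C@H](C)[C@@H](OC(C)=O)CC2
F2 | step 9 | methyl 3β-acetoxy-14,14-dibromo-5β,10β-methano-12,13,14-trinoreudesman-11-oate | COC(=O)[C@@H]1CC[C@]23C(Br)(Br)[C@@]2(C1)[C@H](C)[C@@H](OC(C)=O)CC3
F3 | step 9 | methyl 3β-acetoxy-5β,10β-methano-12,13,14-trinoreudesman-11-oate | COC(=O)[C@@H]1CC[C@]23C[C@@]2(C1)[C@H](C)[C@@H](OC(C)=O)CC3
F4 | step 19 | methyl 3β-(tert-butyldimethylsilyloxy)-5α-hydroperoxyeudesma-4(15),11(13)-dien-12-oate | C=C(C(=O)OC)[C@@H]1CC[C@@]2(C)CC[C@H](O[Si](C)(C)C(C)(C)C)C(=C)[C@]2(OO)C1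
F5 | step 19 | 2-methoxyprop-2-yl perketal of F4 | C=C(C(=O)OC)[C@@H]1CC[C@@]2(C)CC[C@H](O[Si](C)(C)C(C)(C)C)C(=C)[C@]2(OOC(C)(C)OC)C1
F6 | step 19 | methyl 3β-hydroxy-5α-(2-methoxyprop-2-ylperoxy)eudesma-4(15),11(13)-dien-12-oate | C=C(C(=O)OC)[C@@H]1CC[C@@]2(C)CC[C@H](O)C(=C)[C@]2(OOC(C)(C)OC)C1
F7 | step 19 | methyl 3β-angeloyloxy-5α-(2-methoxyprop-2-ylperoxy)eudesma-4(15),11(13)-dien-12-oate | C=C(C(=O)OC)[C@@H]1CC[C@@]2(C)CC[C@H](OC(=O)/C(C)=C\C)C(=C)[C@]2(OOC(C)(C)OC)C1
F8 | step 8 | methyl 3α-hydroxy-12,13,14-trinoreudesm-5(10)-en-11-oate | COC(=O)[C@@H]1CCC2=C(C1)[C@H](C)[C@H](O)CC2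
F9 | step 8 | methyl 3β-(4-nitrobenzoyloxy)-12,13,14-trinoreudesm-5(10)-en-11-oate | COC(=O)[C@@H]1CCC2=C(C1)[C@H](C)[C@@H](OC(=O)c3ccc(cc3)[N+](=O)[O-])CC2
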